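The route rests on cutting the two aryl–C7 bonds that join the terminal guaiacyl rings to units A and C. Each C7 carbinol carbon lies next to a C8 whose oxygen is an aryl ether (O4 of ring B for unit A, O4 of one syringyl ring of the furofuran core for unit C); both pairs are erythro, in mirror-image sense. One twofold, non-chelated Felkin–Anh arylation of a bis(α-aryloxy aldehyde) therefore makes both C–C bonds and both C7 stereocentres at once. The bis-aldehyde is the (−)-syringaresinol core carrying threo unit B as its 7,9-acetonide, with triisopropylsilyl ethers on the C9 oxygens beside both aldehyde carbons.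

Key step: step 18

Remark on the chemistry: lignan numbering is used (in every C6C3 unit C7 is the benzylic carbon, C8 its neighbour, C9 the CH2O carbon and O4 the phenolic oxygen); the two terminal phenols travel as triisopropylsilyl ethers, so that once the benzylic carbinols exist only fluoride and aqueous acetic acid are needed; where more than one molecule of a numbered compound is built into a product (steps 3 and 18), the further molecule is also named on the line of atom-adding reagents.

Step 1
Reactants: 1 syringaldehyde (4-hydroxy-3,5-dimethoxybenzaldehyde)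
Product: 2 ethyl (E)-sinapate [ethyl (E)-3-(4-hydroxy-3,5-dimethoxyphenyl)prop-2-enoate]
Conditions: Ph3P=CHCO2Et (1.3 equiv), toluene, 100 °C
Reagents that add atoms: ethyl (triphenylphosphoranylidene)acetate, CCOC(=O)C=P(c1ccccc1)(c1ccccc1)c1ccccc1
Why: Wittig olefination with a stabilised ylide, which tolerates the free phenol and should give the (E)-enoate through the favoured trans oxaphosphetane.

Step 2
Reactants: 2 ethyl (E)-sinapate
Product: 3 sinapyl alcohol [(E)-4-(3-hydroxyprop-1-enyl)-2,6-dimethoxyphenol]
Conditions: i-Bu2AlH (4 equiv), toluene, 0 °C; aq. potassium sodium tartrate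
Reagents that add atoms: none
Why: 1,2-reduction of the unsaturated ester by the aluminium hydride (the phenol is deprotonated first and set free again on work-up), the established access to monolignols.

Step 3
Reactants: 3 sinapyl alcohol (two molecules per furofuran; the enantiomer pair written for 4 takes four)
Product: 4 rac-syringaresinol [racemic 8–8′-linked furofuran with both 4-hydroxy-3,5-dimethoxyphenyl groups exo on the cis-fused 3,7-dioxabicyclo[3.3.0]octane]
Conditions: FeCl3·6H2O (1.1 equiv per molecule of 3), acetone/H2O, rt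
Reagents that add atoms: sinapyl alcohol (the further molecules of 3 that are coupled), COc1cc(/C=C/CO)cc(OC)c1O
Why: biomimetic oxidative phenol coupling (a dehydrodimerisation) in which one-electron oxidation of two molecules of 3 gives phenoxy radicals that couple at C8–C8′ (ring positions 3 and 5 are blocked by methoxy groups) and the two C9 hydroxyls then add to the quinone methide carbons C7′ and C7, closing the cis-fused bis-tetrahydrofuran with both aryl groups exo, as the racemate because nothing chiral is present.

Step 4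
Reactants: 4 rac-syringaresinol
Product: 5 (−)-syringaresinol [(7R,8S,7′R,8′S) enantiomer]
Conditions: preparative HPLC on cellulose tris(3,5-dimethylphenylcarbamate), hexane/i-PrOH
Reagents that add atoms: none
Why: chromatographic resolution on a polysaccharide carbamate phase separates the enantiomers, and the (7R,8S,7′R,8′S) form is the one known as laevorotatory, so it can be identified by the sign of its rotation.

Step 5
Reactants: 6 (S)-4-benzyloxazolidin-2-one
Product: 8 (S)-4-benzyl-3-(bromoacetyl)oxazolidin-2-one, via N-lithio oxazolidinone 7 (not isolated)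
Conditions: n-BuLi (1.0 equiv), THF, −78 °C; BrCH2COBr (1.1 equiv), −78 → 0 °C
Reagents that add atoms: bromoacetyl bromide, BrCC(Br)=O
Why: N-acylation of the lithiated oxazolidinone by the acid bromide (standard imide formation for auxiliary chemistry), which leaves the alkyl bromide and the C4 stereocentre untouched.

Step 6
Reactants: 5 (−)-syringaresinol; 8 (S)-4-benzyl-3-(bromoacetyl)oxazolidin-2-one
Product: 9 core mono-glycolyl imide [5 with one phenol O4 alkylated by CH2C(=O)–N of (S)-4-benzyloxazolidin-2-one; other phenol free]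
Conditions: 8 (0.8 equiv), K2CO3 (1.0 equiv), acetone, rt; unreacted 5 recycled
Reagents that add atoms: none
Why: Williamson ether synthesis in which the phenoxide displaces the activated α-bromo imide by SN2; the two phenols are equivalent through the C2 axis of 5, so the statistical monoalkylation, favoured by the deficit of 8, can give only one mono-ether.

Step 7
Reactants: 10 methyl (S)-2,2-dimethyl-1,3-dioxolane-4-carboxylate
Product: 11 methyl (S)-2,3-dihydroxypropanoate
Conditions: p-toluenesulfonic acid monohydrate (0.05 equiv), MeOH, rt; NaHCO3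
Reagents that add atoms: none
Why: acid-catalysed transketalisation to methanol removes the isopropylidene group without touching the methyl ester or the stereocentre.

Step 8
Reactants: 11 methyl (S)-2,3-dihydroxypropanoate
Product: 12 methyl (S)-2-hydroxy-3-(triisopropylsilyloxy)propanoate
Conditions: i-Pr3SiCl (1.05 equiv), imidazole (2.2 equiv), CH2Cl2, 0 °C → rt
Reagents that add atoms: triisopropylsilyl chloride, CC(C)[Si](Cl)(C(C)C)C(C)C
Why: silylation with the bulky silyl chloride is selective for the primary hydroxyl over the hindered, less nucleophilic α-hydroxy ester hydroxyl.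

Step 9
Reactants: 9 core mono-glycolyl imide; 12 methyl (S)-2-hydroxy-3-(triisopropylsilyloxy)propanoate
Product: 13 arm-C ester imide [9 whose free phenol O4 carries (R)-CH(CO2Me)CH2OSi(i-Pr)3]
Conditions: 12 (1.5 equiv), PPh3 (1.6 equiv), DIAD (1.6 equiv), toluene, 0 °C → rt
Reagents that add atoms: none
Why: Mitsunobu etherification in which the phenol of 9 displaces the oxyphosphonium ion of the α-hydroxy ester by SN2 with inversion, turning (S)-C2 of 12 into the (R)-configured C8 of unit C.

Step 10
Reactants: 14 methyl (R)-2,2-dimethyl-1,3-dioxolane-4-carboxylate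
Product: 15 methyl (R)-2,3-dihydroxypropanoate
Conditions: p-toluenesulfonic acid monohydrate (0.05 equiv), MeOH, rt; NaHCO3
Reagents that add atoms: none
Why: acid-catalysed transketalisation to methanol, as for the enantiomer, with the stereocentre not involved.

Step 11
Reactants: 15 methyl (R)-2,3-dihydroxypropanoate
Product: 16 methyl (R)-2-hydroxy-3-(triisopropylsilyloxy)propanoate
Conditions: i-Pr3SiCl (1.05 equiv), imidazole (2.2 equiv), CH2Cl2, 0 °C → rt
Reagents that add atoms: triisopropylsilyl chloride, CC(C)[Si](Cl)(C(C)C)C(C)C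
Why: selective silylation of the primary hydroxyl by the bulky silyl chloride, as for the enantiomer.

Step 12
Reactants: 17 vanillin (4-hydroxy-3-methoxybenzaldehyde); 16 methyl (R)-2-hydroxy-3-(triisopropylsilyloxy)propanoate
Product: 18 methyl (S)-2-(4-formyl-2-methoxyphenoxy)-3-(triisopropylsilyloxy)propanoate
Conditions: 16 (1.1 equiv), PPh3 (1.2 equiv), DIAD (1.2 equiv), THF, 0 °C → rt
Reagents that add atoms: none
Why: Mitsunobu etherification of the acidic phenol of vanillin with inversion at C2 of 16, which sets the (S)-configured C8 of unit A on the future ring B.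

Step 13
Reactants: 13 arm-C ester imide; 18 methyl (S)-2-(4-formyl-2-methoxyphenoxy)-3-(triisopropylsilyloxy)propanoate
Product: 20 syn-aldol adduct, via boron enolate 19 (not isolated)
Conditions: n-Bu2BOTf (1.2 equiv), i-Pr2NEt (1.4 equiv), CH2Cl2, −78 → 0 °C; 18 (1.3 equiv), −78 → 0 °C; aq. NaH2PO4/Na2HPO4 (pH 7), MeOH, H2O2, 0 °C
Reagents that add atoms: none
Why: Evans syn-aldol reaction in which soft enolisation gives the (Z)-boron enolate 19, which reacts through a Zimmerman–Traxler chair on the enolate face away from the benzyl group of the (S)-auxiliary, so that the (2S,3R)-3-hydroxy-2-aryloxy imide forms with C7 (R) and C8 of unit B syn, the threo (7R,8R) arrangement after reduction, while the hindered α-aryloxy esters are not enolised by the small excess of boron triflate.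

Step 14
Reactants: 20 syn-aldol adduct
Product: 21 tetraol [unit B as free (7R,8R)-7,9-diol; arms A and C each ArO–CH(CH2OH)CH2OSi(i-Pr)3 with unchanged spatial arrangement at C8]
Conditions: LiBH4 (6 equiv), MeOH (6 equiv), THF, 0 °C → rt; aq. NH4Cl
Reagents that add atoms: none
Why: borohydride reduction cleaves the imide to the C9 alcohol of unit B with release of the auxiliary and reduces both α-aryloxy methyl esters to primary alcohols, without touching a stereocentre and without migration of the bulky silyl ethers.

Step 15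
Reactants: 21 tetraol
Product: 22 unit-B acetonide diol [21 with O7 and O9 of unit B bridged as (4R,5R)-2,2-dimethyl-1,3-dioxane; both arm CH2OH free]
Conditions: Me2C(OMe)2 (5 equiv), pyridinium p-toluenesulfonate (0.1 equiv), acetone, rt; then MeOH, 10 min; Et3N
Reagents that add atoms: 2,2-dimethoxypropane, COC(C)(C)OC
Why: thermodynamically controlled acetalisation in which only the 1,3-diol of unit B can close a cyclic isopropylidene acetal (the cis-4-aryl-5-aryloxy-1,3-dioxane that a threo diol gives, with the aryl group equatorial and the aryloxy group axial at C5), while any acyclic mixed ketal of the isolated primary alcohols is removed by the brief methanolysis.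

Step 16
Reactants: 22 unit-B acetonide diol
Product: 23 core–unit-B bis-aldehyde [22 with both arm CH2OH oxidised to CHO; (8S) at arm A and (8R) at arm C]
Conditions: Dess–Martin periodinane (3 equiv), NaHCO3 (10 equiv), CH2Cl2, 0 °C → rt; short silica pad, used at once
Reagents that add atoms: none
Why: Dess–Martin oxidation of both primary alcohols under buffered, base-free conditions should give the two α-aryloxy aldehydes without enolisation, so that C8 of arms A and C keeps its configuration.

Step 17
Reactants: 24 4-bromo-2-methoxyphenol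
Product: 25 (4-bromo-2-methoxyphenoxy)triisopropylsilane
Conditions: i-Pr3SiCl (1.1 equiv), imidazole (2.2 equiv), DMF, rt
Reagents that add atoms: triisopropylsilyl chloride, CC(C)[Si](Cl)(C(C)C)C(C)C
Why: silylation of the phenol with the silyl chloride and imidazole gives a bulky aryl silyl ether that withstands bromine–lithium exchange and leaves later with fluoride.

Step 18
Reactants: 23 core–unit-B bis-aldehyde; 25 (4-bromo-2-methoxyphenoxy)triisopropylsilane (two molecules are built in)
Product: 28 fully assembled protected target, via aryllithium 26 (not isolated), via aryltitanium 27 (not isolated)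
Conditions: 25 (6 equiv), n-BuLi (6 equiv), THF, −78 °C; ClTi(Oi-Pr)3 (6.5 equiv), −78 → −40 °C; 23, THF, −78 → −20 °C; aq. NH4Cl
Reagents that add atoms: (4-bromo-2-methoxyphenoxy)triisopropylsilane (the second molecule of 25, as its aryl group), COc1cc(Br)ccc1O[Si](C(C)C)(C(C)C)C(C)C
Why: The aryltitanium triisopropoxide 27 transfers its aryl group to each aldehyde carbon through an open, non-chelated transition state of the polar Felkin–Anh type, the closest known reaction being the non-chelation-controlled addition of organotitanium alkoxides to α-alkoxy aldehydes. No ring is closed; the two aryl–C7 bonds and the C7 stereocentres of units A and C are formed. Each C7 is set by 1,2-induction from its own C8: the C8–OAr bond lies anti to the incoming aryl group and the nucleophile passes the C8 hydrogen, not the CH2OSi arm, which gives the anti (erythro) carbinol, 7R from (8S) at unit A and 7S from (8R) at unit C. The selectivity needed is Felkin over chelate addition, and it is secured by the weakly basic aryl ether oxygens, the bulky silyl ethers on C9 and the low Lewis acidity of the titanium alkoxide. The non-basic titanium reagent should also avoid enolisation of the aldehydes, so that C8 is not epimerised and the C9 silyloxy group is not eliminated. The stereocentres of the core and of unit B are remote, so the two termini should react independently by the same rule.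

Step 19
Reactants: 28 fully assembled protected target
Product: 29 unit-B acetonide of the target [all four silyl groups removed; acetonide kept]
Conditions: Bu4NF (8 equiv), AcOH (8 equiv), THF, 0 °C → rt
Reagents that add atoms: none
Why: fluoride-induced desilylation through pentacoordinate silicon removes the two aryl and the two primary triisopropylsilyl ethers, and the acetic acid buffer keeps the freed phenols from forming quinone methides with the adjacent carbinols.

Step 20
Reactants: 29 unit-B acetonide of the target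
Product: 30 target CNP0316493.1
Conditions: AcOH/H2O 4:1, THF, 35 °C
Reagents that add atoms: none
Why: acid-catalysed acetal hydrolysis through the tertiary oxocarbenium ion of the isopropylidene group, in which the weak acid and the absence of an alcohol solvent should spare the benzylic carbinols and the furofuran from ionisation at C7.

Compound list

1 | syringaldehyde | COc1cc(C=O)cc(OC)c1O | starting material
2 | ethyl (E)-sinapate | CCOC(=O)/C=C/c1cc(OC)c(O)c(OC)c1 | intermediate
3 | sinapyl alcohol | COc1cc(/C=C/CO)cc(OC)c1O | intermediate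
4 | rac-syringaresinol (racemate; one molecule of each enantiomer written) | COc1cc([C@@H]2OC[C@@H]3[C@H]2CO[C@H]3c2cc(OC)c(O)c(OC)c2)cc(OC)c1O.COc1cc([C@H]2OC[C@H]3[C@@H]2CO[C@@H]3c2cc(OC)c(O)c(OC)c2)cc(OC)c1O | intermediate
5 | (−)-syringaresinol, (7R,8S,7′R,8′S) | COc1cc([C@@H]2OC[C@@H]3[C@H]2CO[C@H]3c2cc(OC)c(O)c(OC)c2)cc(OC)c1O | intermediate
6 | (S)-4-benzyloxazolidin-2-one | O=C1N[C@@H](Cc2ccccc2)CO1 | starting material
7 | N-lithio (S)-4-benzyloxazolidin-2-one | O=C1OC[C@H](Cc2ccccc2)N1[Li] | intermediate
8 | (S)-4-benzyl-3-(bromoacetyl)oxazolidin-2-one | O=C(CBr)N1[C@@H](Cc2ccccc2)COC1=O | intermediate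
9 | core mono-glycolyl imide | COc1cc([C@@H]2OC[C@@H]3[C@H]2CO[C@H]3c2cc(OC)c(O)c(OC)c2)cc(OC)c1OCC(=O)N1[C@@H](Cc2ccccc2)COC1=O | intermediate
10 | methyl (S)-2,2-dimethyl-1,3-dioxolane-4-carboxylate | COC(=O)[C@@H]1COC(C)(C)O1 | starting material
11 | methyl (S)-2,3-dihydroxypropanoate | COC(=O)[C@@H](O)CO | intermediate
12 | methyl (S)-2-hydroxy-3-(triisopropylsilyloxy)propanoate | COC(=O)[C@@H](O)CO[Si](C(C)C)(C(C)C)C(C)C | intermediate
13 | arm-C ester imide | COc1cc([C@@H]2OC[C@@H]3[C@H]2CO[C@H]3c2cc(OC)c(O[C@H](CO[Si](C(C)C)(C(C)C)C(C)C)C(=O)OC)c(OC)c2)cc(OC)c1OCC(=O)N1[C@@H](Cc2ccccc2)COC1=O | intermediate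
14 | methyl (R)-2,2-dimethyl-1,3-dioxolane-4-carboxylate | COC(=O)[C@H]1COC(C)(C)O1 | starting material
15 | methyl (R)-2,3-dihydroxypropanoate | COC(=O)[C@H](O)CO | intermediate
16 | methyl (R)-2-hydroxy-3-(triisopropylsilyloxy)propanoate | COC(=O)[C@H](O)CO[Si](C(C)C)(C(C)C)C(C)C | intermediate
17 | vanillin | COc1cc(C=O)ccc1O | starting material
18 | methyl (S)-2-(4-formyl-2-methoxyphenoxy)-3-(triisopropylsilyloxy)propanoate | COC(=O)[C@H](CO[Si](C(C)C)(C(C)C)C(C)C)Oc1ccc(C=O)cc1OC | intermediate
19 | (Z)-dibutylboron enolate of 13 | COc1cc([C@@H]2OC[C@@H]3[C@H]2CO[C@H]3c2cc(OC)c(O[C@H](CO[Si](C(C)C)(C(C)C)C(C)C)C(=O)OC)c(OC)c2)cc(OC)c1O/C=C(\OB(CCCC)CCCC)N1[C@@H](Cc2ccccc2)COC1=O | intermediate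
20 | syn-aldol adduct [(S)-4-benzyl-3-acyloxazolidin-2-one; acyl = (2S,3R)-3-hydroxy-3-aryl-2-(core O4-aryloxy)propanoyl; aryl = ring B carrying arm A as (S)-OCH(CO2Me)CH2OSi(i-Pr)3; arm C ester unchanged] | COC(=O)[C@H](CO[Si](C(C)C)(C(C)C)C(C)C)Oc1ccc([C@@H](O)[C@H](Oc2c(OC)cc([C@@H]3OC[C@@H]4[C@H]3CO[C@H]4c3cc(OC)c(O[C@H](CO[Si](C(C)C)(C(C)C)C(C)C)C(=O)OC)c(OC)c3)cc2OC)C(=O)N2[C@@H](Cc3ccccc3)COC2=O)cc1OC | intermediate
21 | tetraol | OC[C@H](CO[Si](C(C)C)(C(C)C)C(C)C)Oc1ccc([C@@H](O)[C@@H](CO)Oc2c(OC)cc([C@@H]3OC[C@@H]4[C@H]3CO[C@H]4c3cc(OC)c(O[C@H](CO[Si](C(C)C)(C(C)C)C(C)C)CO)c(OC)c3)cc2OC)cc1OC | intermediate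
22 | unit-B acetonide diol | OC[C@H](CO[Si](C(C)C)(C(C)C)C(C)C)Oc1ccc([C@@H](OC(C)(C)OC2)[C@@H]2Oc2c(OC)cc([C@@H]3OC[C@@H]4[C@H]3CO[C@H]4c3cc(OC)c(O[C@H](CO[Si](C(C)C)(C(C)C)C(C)C)CO)c(OC)c3)cc2OC)cc1OC | intermediate
23 | core–unit-B bis-aldehyde | O=C[C@H](CO[Si](C(C)C)(C(C)C)C(C)C)Oc1ccc([C@@H](OC(C)(C)OC2)[C@@H]2Oc2c(OC)cc([C@@H]3OC[C@@H]4[C@H]3CO[C@H]4c3cc(OC)c(O[C@H](CO[Si](C(C)C)(C(C)C)C(C)C)C=O)c(OC)c3)cc2OC)cc1OC | intermediate
24 | 4-bromo-2-methoxyphenol | COc1cc(Br)ccc1O | starting material
25 | (4-bromo-2-methoxyphenoxy)triisopropylsilane | COc1cc(Br)ccc1O[Si](C(C)C)(C(C)C)C(C)C | intermediate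
26 | [3-methoxy-4-(triisopropylsilyloxy)phenyl]lithium | COc1cc([Li])ccc1O[Si](C(C)C)(C(C)C)C(C)C | intermediate
27 | [3-methoxy-4-(triisopropylsilyloxy)phenyl]titanium triisopropoxide | COc1cc([Ti](OC(C)C)(OC(C)C)OC(C)C)ccc1O[Si](C(C)C)(C(C)C)C(C)C | intermediate
28 | fully assembled protected target [unit A (7R,8S) and unit C (7S,8R) with free C7 carbinols; C9–OSi(i-Pr)3 on units A and C; unit B acetonide; both terminal phenols as Si(i-Pr)3 ethers] | COc1cc([C@@H](O)[C@H](CO[Si](C(C)C)(C(C)C)C(C)C)Oc2ccc([C@@H](OC(C)(C)OC3)[C@@H]3Oc3c(OC)cc([C@@H]4OC[C@@H]5[C@H]4CO[C@H]5c4cc(OC)c(O[C@H](CO[Si](C(C)C)(C(C)C)C(C)C)[C@@H](O)c5ccc(O[Si](C(C)C)(C(C)C)C(C)C)c(OC)c5)c(OC)c4)cc3OC)cc2OC)ccc1O[Si](C(C)C)(C(C)C)C(C)C | intermediate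
29 | unit-B acetonide of the target | COc1cc([C@@H](O)[C@H](CO)Oc2ccc([C@@H](OC(C)(C)OC3)[C@@H]3Oc3c(OC)cc([C@@H]4OC[C@@H]5[C@H]4CO[C@H]5c4cc(OC)c(O[C@H](CO)[C@@H](O)c5ccc(O)c(OC)c5)c(OC)c4)cc3OC)cc2OC)ccc1O | intermediate
30 | CNP0316493.1 | COc1cc([C@@H](O)[C@H](CO)Oc2ccc([C@@H](O)[C@@H](CO)Oc3c(OC)cc([C@@H]4OC[C@@H]5[C@H]4CO[C@H]5c4cc(OC)c(O[C@H](CO)[C@@H](O)c5ccc(O)c(OC)c5)c(OC)c4)cc3OC)cc2OC)ccc1O | target

Total step count: 20. Longest linear sequence: 13 steps (steps 1–4, 6, 9, 13–16, 18, 19 and 20, from syringaldehyde).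

Steps most likely to fail

Step 18. Facial selectivity may be insufficient at one or both aldehydes, because a chelate-type addition can compete with the Felkin mode. The fallback sets the two C7 centres by hydride delivery to ketones and not by the C–C addition. It sets out from 28 obtained as a mixture of C7 epimers. Dess–Martin oxidation of both carbinols (NaHCO3, CH2Cl2) should give the bis(aryl ketone) F1. Reduction with Zn(BH4)2 in Et2O at −30 °C runs under chelation control: zinc bridges the C7 carbonyl and the C8 aryl ether oxygen, and hydride enters past the C8 hydrogen. At each terminus this gives the anti (erythro) carbinol, so the sequence comes back to the route at 28.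

Step 9. The phenol of 9 is flanked by two methoxy groups, so SN2 attack on the oxyphosphonium ion may be slow and the activated ester may be lost by elimination or by alkylation of the hydrazide. The fallback replaces the redox condensation by alkylation with a pre-formed sulfonate. It sets out from 12, which with Tf2O and 2,6-lutidine (CH2Cl2, −78 °C) should give methyl (S)-2-(trifluoromethylsulfonyloxy)-3-(triisopropylsilyloxy)propanoate F2. The phenoxide of 9 (K2CO3, MeCN, −20 °C → rt) displaces the triflate with inversion, and the sequence comes back to the route at 13.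

Step 13. The boron triflate may be sequestered by the many ether oxygens or may enolise the α-aryloxy ester of arm C, which would give incomplete conversion or erosion at C8 of unit C. The fallback takes that ester out of the enolate partner and attaches arm C afterwards by SN2; it sets out from 9, with 18 as the aldehyde. The aldol is run on 9 itself with a second equivalent of n-Bu2BOTf and i-Pr2NEt, which masks the free phenol as its dibutylborinate, and non-oxidative work-up (MeOH, aqueous buffer) should give the phenolic aldol adduct F3. LiBH4 (MeOH, THF) then reduces the imide and the arm-A ester to the phenolic tetraol F4, and 2,2-dimethoxypropane with pyridinium p-toluenesulfonate gives the phenolic acetonide F5. The phenoxide of F5 (K2CO3, MeCN, −20 °C) displaces the triflate F2, made from 12 as in the fallback to step 9, with inversion and without competition from the neutral hydroxyls, to give the arm-C ester F6. LiBH4 reduction of F6 comes back to the route at 22.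

Further compounds

F1 | step 18 | bis(aryl ketone) of 28 (C7 of units A and C as C=O) | COc1cc(C(=O)[C@H](CO[Si](C(C)C)(C(C)C)C(C)C)Oc2ccc([C@@H](OC(C)(C)OC3)[C@@H]3Oc3c(OC)cc([C@@H]4OC[C@@H]5[C@H]4CO[C@H]5c4cc(OC)c(O[C@H](CO[Si](C(C)C)(C(C)C)C(C)C)C(=O)c5ccc(O[Si](C(C)C)(C(C)C)C(C)C)c(OC)c5)c(OC)c4)cc3OC)cc2OC)ccc1O[Si](C(C)C)(C(C)C)C(C)C
F2 | step 9 | methyl (S)-2-(trifluoromethylsulfonyloxy)-3-(triisopropylsilyloxy)propanoate | COC(=O)[C@@H](OS(=O)(=O)C(F)(F)F)CO[Si](C(C)C)(C(C)C)C(C)C
F3 | step 13 | phenolic aldol adduct (20 without arm C, core phenol free) | COC(=O)[C@H](CO[Si](C(C)C)(C(C)C)C(C)C)Oc1ccc([C@@H](O)[C@H](Oc2c(OC)cc([C@@H]3OC[C@@H]4[C@H]3CO[C@H]4c3cc(OC)c(O)c(OC)c3)cc2OC)C(=O)N2[C@@H](Cc3ccccc3)COC2=O)cc1OC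
F4 | step 13 | phenolic tetraol (unit B 7,9-diol, arm A CH2OH, core phenol free) | OC[C@H](CO[Si](C(C)C)(C(C)C)C(C)C)Oc1ccc([C@@H](O)[C@@H](CO)Oc2c(OC)cc([C@@H]3OC[C@@H]4[C@H]3CO[C@H]4c3cc(OC)c(O)c(OC)c3)cc2OC)cc1OC
F5 | step 13 | phenolic acetonide (unit B acetonide, arm A CH2OH, core phenol free) | OC[C@H](CO[Si](C(C)C)(C(C)C)C(C)C)Oc1ccc([C@@H](OC(C)(C)OC2)[C@@H]2Oc2c(OC)cc([C@@H]3OC[C@@H]4[C@H]3CO[C@H]4c3cc(OC)c(O)c(OC)c3)cc2OC)cc1OC
F6 | step 13 | arm-C ester of F5 (core O4 carrying (R)-CH(CO2Me)CH2OSi(i-Pr)3) | OC[C@H](CO[Si](C(C)C)(C(C)C)C(C)C)Oc1ccc([C@@H](OC(C)(C)OC2)[C@@H]2Oc2c(OC)cc([C@@H]3OC[C@@H]4[C@H]3CO[C@H]4c3cc(OC)c(O[C@H](CO[Si](C(C)C)(C(C)C)C(C)C)C(=O)OC)c(OC)c3)cc2OC)cc1OC
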